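We have 4.0 min in each set-up, on average in the tank, and the same amounts go in by different routes.

all flasks: substrate 0.25 M; third reagent 0.275 M

| run | partner | second reagent | time | remark |
|---|---|---|---|---|
| north-east | 0.300 M (fed, over 4.00 min) | 0.225 M | 4.0 min | all but partner at the start; partner goes in evenly over 4.00 min, the run ends at 4.0 min |
| west | 0.300 M | 0.225 M |  | a single well-mixed tank run continuously and read at steady state, 4.0 min in it on average |
| south | 0.300 M | 0.225 M | 4.0 min | a closed flask charged with all of it at once and left for 4.0 min |
| north | 0.300 M | 0.225 M (fed, over 4.00 min) | 4.0 min | a stirred flask in which second reagent is dosed at a steady rate over 4.00 min without added volume, worked up at 4.0 min |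

    substrate + partner → intermediate A (k1 = 0.15 /M/s)
    second reagent + intermediate A → intermediate B (k2 = 0.34 /M/s)
    third reagent + intermediate B → target (k3 = 0.0071 /M/s)
    target ⇌ isomer of the product (K4 = 13, k4 = 0.028 /s)
    second reagent + target → over-reaction product (k5 = 0.15 /M/s)

- the stated concentrations are those of everything mixed, before any reaction; amounts are the same in each set-up
- the feed brings no volume worth counting
- run time (north-east): 4.0 min

- the set-up with the highest amount of intermediate A at the outlet or at the end, in percent of the substrate put in ("none" if the first two lie within 2 percentage points) (north-east / west / south / north / none)
- amount of intermediate A at the outlet or at the end, in percent of the substrate put in, north-east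
- amount of intermediate A at the outlet or at the end, in percent of the substrate put in, west
- amount of intermediate A at the outlet or at the end, in percent of the substrate put in, south
- amount of intermediate A at the outlet or at the end, in percent of the substrate put in, north

Step 1 makes intermediate A and step 2 spends it, so the answer is what those two steps leave between them. In south, with the other charges as they stand, intermediate A has a half-life of 0.15 min by step 2 alone. The time is 26.7 of those half-lives, so it is far longer than that half-life, which gives step 2 room to use the second reagent there is. But that charge is 0.900 equivalents of substrate, which makes second reagent the limiting reagent of this step.

So we carry the shortfall g, one minus the charge of second reagent over the charge of substrate: g = 10.0% of the substrate, the part that second reagent cannot carry past intermediate A. Second reagent left over raises intermediate A, and so does step 5, which also spends second reagent, while unreacted substrate lowers it. We commit to 10.0% for south. In north, second reagent still enters up to 4.00 min, so we expect more than 10.0% there, and our reckoning stops at that bound.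

The forecast gives 13.5% for north-east, 14.7% for west, 11.7% for south and 22.2% for north, so it picks north: “Dosing keeps second reagent scarce while substrate conversion runs ahead, so A accumulates.” Our figure for south is lower than its figure.

The simulation gives 13.4% for north-east, 14.7% for west, 12.6% for south and 22.2% for north, so north is highest.

South ends 2.6 percentage points above g, with 2.97% as over-reaction product, 3.20% of its substrate unreacted and 3.11% of its own second reagent left. A neighbour of south takes 0.56 M of second reagent, which is 2.24 equiv. There g comes to −124%, below zero, so second reagent has no shortfall, and the half-life of intermediate A by step 2 alone at that charge is 0.0607 min. That neighbour ends at 0.328% of intermediate A, with 49.3% of its own second reagent left and 17.1% as over-reaction product.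

(All constants are those of an exercise; the result is computed.)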